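**Plan**
Core numbering: C1 (C–OH bridgehead), C2 (ArCH), O3, C4, C5 (CH bridgehead), C6 (ArCH), O7, C8; ring B = C1–C2–O3–C4–C5, ring A = C5–C6–O7–C8–C1; Ar = 3,4-dimethoxyphenyl.
Retrosynthesis: cut O7–C8 (ring A) first, then C5–C6 and C1–O together (isoxazoline from a nitrile oxide and a C1=C5 alkene), then C1=C5 (metathesis), O3–C4 (O-allylation) and C1–C2 (Morita–Baylis–Hillman).
Enabling feature: on ring B the C1–O bond and the C5–C6 bond lie on one face, anti to the C2 aryl, which is the cis C–O/C–C pair a suprafacial nitrile oxide addition lays across C1=C5 of a 2-aryl-2,5-dihydrofuran.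
Forward: acyclic allylic alcohol, ring B by ring-closing metathesis, isoxazoline across C1=C5, N–O cleavage, ring A by displacement at C8 by the C6 alkoxide.
Stereochemistry: C2 from a Sharpless kinetic resolution; C1 and C5 relayed from C2 in the cycloaddition; C6 by Felkin–Anh hydride addition; the strained ring fusion is formed in an irreversible SN2 step that touches no stereocentre.

Key step: step 8

Remark: the SMILES is read as written, that is with C1–OH and C5–H on opposite faces (trans-fused 3,7-dioxabicyclo[3.3.0]octane, 1S,2S,5S,6R); the route is built for this isomer.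

**Step 1**
Reactants: 1 veratraldehyde; 2 methyl acrylate
Product: 3 methyl 2-[(3,4-dimethoxyphenyl)(hydroxy)methyl]prop-2-enoate (racemic)
Conditions: DABCO (1.0 equiv), MeOH, rt, 5–7 d
Reagents that add atoms: none
Why: Morita–Baylis–Hillman reaction, in which the amine–acrylate zwitterion adds to the aldehyde and the amine is then expelled; the carbinol is formed racemic and is resolved in step 4.

**Step 2**
Reactants: 3 methyl 2-[(3,4-dimethoxyphenyl)(hydroxy)methyl]prop-2-enoate
Product: 4 2-[(3,4-dimethoxyphenyl)(hydroxy)methyl]prop-2-en-1-ol (racemic)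
Conditions: i-Bu2AlH (3.2 equiv), CH2Cl2, −78 → 0 °C; aq. KNaC4H4O6 (Rochelle salt)
Reagents that add atoms: none
Why: 1,2-reduction of the enoate ester by i-Bu2AlH gives the allylic alcohol and leaves the 1,1-disubstituted alkene untouched.

**Step 3**
Reactants: 4 2-[(3,4-dimethoxyphenyl)(hydroxy)methyl]prop-2-en-1-ol
Product: 5 2-[(3,4-dimethoxyphenyl)(hydroxy)methyl]prop-2-en-1-yl pivalate (racemic)
Conditions: pivaloyl chloride (1.05 equiv), pyridine, CH2Cl2, −20 → 0 °C
Reagents that add atoms: pivaloyl chloride, CC(C)(C)C(=O)Cl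
Why: chemoselective esterification, since the bulky acyl chloride acylates the primary allylic hydroxyl much faster than the hindered secondary benzylic one.

**Step 4**
Reactants: 5 2-[(3,4-dimethoxyphenyl)(hydroxy)methyl]prop-2-en-1-yl pivalate (racemic)
Product: 6 (S)-2-[(3,4-dimethoxyphenyl)(hydroxy)methyl]prop-2-en-1-yl pivalate
Conditions: Ti(OiPr)4 (0.2 equiv), D-(−)-diisopropyl tartrate (0.3 equiv), t-BuOOH (0.6 equiv), 4 Å molecular sieves, CH2Cl2, −20 °C, to about 55–60% conversion
Reagents that add atoms: none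
Why: Sharpless kinetic resolution of a 2-substituted secondary allylic alcohol, in which the D-(−)-tartrate catalyst epoxidizes the (R)-carbinol faster (oxygen delivered to the face carrying the carbinol hydrogen), so the (S)-alcohol that becomes C2 should be recovered.

**Step 5**
Reactants: 6 (S)-2-[(3,4-dimethoxyphenyl)(hydroxy)methyl]prop-2-en-1-yl pivalate; 7 allyl bromide
Product: 8 (S)-2-[(allyloxy)(3,4-dimethoxyphenyl)methyl]prop-2-en-1-yl pivalate
Conditions: Ag2O (1.5 equiv), allyl bromide (3 equiv), CH2Cl2, rt, dark, 24–48 h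
Reagents that add atoms: none
Why: Ag2O-mediated Williamson-type O-allylation under neutral conditions, which avoids pivaloyl migration and ionization of the electron-rich benzylic carbinol, so the C2 configuration is kept.

**Step 6**
Reactants: 8 (S)-2-[(allyloxy)(3,4-dimethoxyphenyl)methyl]prop-2-en-1-yl pivalate
Product: 9 (S)-[2-(3,4-dimethoxyphenyl)-2,5-dihydrofuran-3-yl]methyl pivalate
Conditions: second-generation Grubbs catalyst RuCl2(=CHPh)(PCy3)(H2IMes) (5 mol%), CH2Cl2, 40 °C
Reagents that add atoms: none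
Why: ring-closing olefin metathesis between the allyl ether and the 1,1-disubstituted alkene closes ring B as the trisubstituted C1=C5 dihydrofuran with loss of ethylene and without touching C2.

**Step 7**
Reactants: 1 veratraldehyde
Product: 10 (E)-3,4-dimethoxybenzaldehyde oxime
Conditions: NH2OH·HCl (1.2 equiv), NaOAc (1.3 equiv), EtOH/H2O, rt
Reagents that add atoms: hydroxylamine hydrochloride, Cl.NO
Why: condensation of the aldehyde with hydroxylamine (oxime formation) supplies the C6–N–O unit of the dipole.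

**Step 8**
Reactants: 9 (S)-[2-(3,4-dimethoxyphenyl)-2,5-dihydrofuran-3-yl]methyl pivalate; 10 (E)-3,4-dimethoxybenzaldehyde oxime
Product: 13 [(3aR,6S,6aS)-3,6-bis(3,4-dimethoxyphenyl)-3a,4,6,6a-tetrahydrofuro[3,4-d]isoxazol-6a-yl]methyl pivalate, via hydroximoyl chloride 11 (not isolated), via nitrile oxide 12 (not isolated)
Conditions: 10 (2.5 equiv), N-chlorosuccinimide (2.5 equiv), DMF, rt, 1 h; then 9 in CH2Cl2, Et3N (2.6 equiv, syringe pump over 12 h), 0 °C → rt
Reagents that add atoms: none
Why: Triethylamine dehydrochlorinates 11 to the nitrile oxide 12, which adds to the C1=C5 double bond of 9 in a concerted, suprafacial Huisgen [3+2] cycloaddition, the reaction type well known for nitrile oxides with trisubstituted cycloalkenes and 2,5-dihydrofurans. The isoxazoline ring is closed by the cycloaddition itself (C5–C6 and C1–O made in one event, the new ring cis-fused to ring B), so no separate ring-closure mode applies. C1 and C5 become stereocentres together: the suprafacial addition fixes C1–O and C5–C6 cis to each other, and the C2 aryl group next to C1 screens its own face, so the dipole should arrive anti to it. The step needs regio- and face selectivity: for steric reasons the carbon terminus of the dipole bonds to the less substituted C5 and the oxygen to the fully substituted C1, and the single C2 stereocentre supplies the facial bias. Slow release of 12 keeps its concentration low and holds back furoxan dimerization while the sluggish trisubstituted alkene reacts. C6 is still sp2 at this stage and is set in step 11.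

**Step 9**
Reactants: 13 [(3aR,6S,6aS)-3,6-bis(3,4-dimethoxyphenyl)-3a,4,6,6a-tetrahydrofuro[3,4-d]isoxazol-6a-yl]methyl pivalate
Product: 15 [(2S,3S,4R)-4-(3,4-dimethoxybenzoyl)-2-(3,4-dimethoxyphenyl)-3-hydroxyoxolan-3-yl]methyl pivalate, via hydroxy imine 14 (not isolated)
Conditions: H2 (1 atm), Raney Ni, B(OH)3 (3 equiv), MeOH/H2O (5:1), rt
Reagents that add atoms: water, O
Why: hydrogenolysis of the isoxazoline N–O bond over Raney Ni followed by hydrolysis of the imine in the boric acid buffer, which unmasks the C1 hydroxyl and the C6 ketone without retro-aldol cleavage or epimerization at C5.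

**Step 10**
Reactants: 15 [(2S,3S,4R)-4-(3,4-dimethoxybenzoyl)-2-(3,4-dimethoxyphenyl)-3-hydroxyoxolan-3-yl]methyl pivalate
Product: 16 [(2S,3S,4R)-3-[(tert-butyldimethylsilyl)oxy]-4-(3,4-dimethoxybenzoyl)-2-(3,4-dimethoxyphenyl)oxolan-3-yl]methyl pivalate
Conditions: t-BuMe2SiOTf (2 equiv), 2,6-lutidine (3 equiv), CH2Cl2, −78 → 0 °C
Reagents that add atoms: tert-butyldimethylsilyl triflate, CC(C)(C)[Si](C)(C)OS(=O)(=O)C(F)(F)F
Why: silyl ether protection of the tertiary C1 hydroxyl with a silyl triflate and a hindered pyridine, mild enough for the base-sensitive β-alkoxy ketone, blocks the oxygen that would otherwise close an epoxide onto C8 in step 13.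

**Step 11**
Reactants: 16 [(2S,3S,4R)-3-[(tert-butyldimethylsilyl)oxy]-4-(3,4-dimethoxybenzoyl)-2-(3,4-dimethoxyphenyl)oxolan-3-yl]methyl pivalate
Product: 17 (2S,3S,4S)-3-[(tert-butyldimethylsilyl)oxy]-2-(3,4-dimethoxyphenyl)-4-[(R)-(3,4-dimethoxyphenyl)(hydroxy)methyl]-3-(hydroxymethyl)oxolane
Conditions: i-Bu2AlH (4.5 equiv), CH2Cl2, −78 °C (2 h) → −20 °C; aq. KNaC4H4O6
Reagents that add atoms: none
Why: i-Bu2AlH reduces the aryl ketone and cleaves the pivalate in one operation, the hydride adding to C6 in the Felkin–Anh sense (anti to the fully substituted C1, past the C5 hydrogen and not the C4 methylene), which should give the 6R carbinol.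

**Step 12**
Reactants: 17 (2S,3S,4S)-3-[(tert-butyldimethylsilyl)oxy]-2-(3,4-dimethoxyphenyl)-4-[(R)-(3,4-dimethoxyphenyl)(hydroxy)methyl]-3-(hydroxymethyl)oxolane
Product: 18 [(2S,3S,4S)-3-[(tert-butyldimethylsilyl)oxy]-2-(3,4-dimethoxyphenyl)-4-[(R)-(3,4-dimethoxyphenyl)(hydroxy)methyl]oxolan-3-yl]methyl 4-methylbenzenesulfonate
Conditions: TsCl (1.3 equiv), Et3N (2 equiv), DMAP (0.1 equiv), CH2Cl2, 0 °C
Reagents that add atoms: p-toluenesulfonyl chloride, Cc1ccc(cc1)S(=O)(=O)Cl
Why: selective sulfonylation of the primary C8 hydroxyl, the secondary benzylic C6 hydroxyl beside the branched C5 reacting more slowly, installs the leaving group without touching a stereocentre.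

**Step 13**
Reactants: 18 [(2S,3S,4S)-3-[(tert-butyldimethylsilyl)oxy]-2-(3,4-dimethoxyphenyl)-4-[(R)-(3,4-dimethoxyphenyl)(hydroxy)methyl]oxolan-3-yl]methyl 4-methylbenzenesulfonate
Product: 19 (1S,2S,5S,6R)-1-[(tert-butyldimethylsilyl)oxy]-2,6-bis(3,4-dimethoxyphenyl)-3,7-dioxabicyclo[3.3.0]octane
Conditions: NaH (1.5 equiv), THF, 0 → 40 °C
Reagents that add atoms: none
Why: intramolecular Williamson etherification (5-exo-tet) in which the C6 alkoxide displaces the C8 tosylate irreversibly, closing the strained trans-fused ring A; C8 has no β-hydrogen, so elimination is excluded, and the C6–O bond is never broken, so C6 keeps its configuration.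

**Step 14**
Reactants: 19 (1S,2S,5S,6R)-1-[(tert-butyldimethylsilyl)oxy]-2,6-bis(3,4-dimethoxyphenyl)-3,7-dioxabicyclo[3.3.0]octane
Product: 20 (1S,2S,5S,6R)-2,6-bis(3,4-dimethoxyphenyl)-3,7-dioxabicyclo[3.3.0]octan-1-ol
Conditions: Bu4NF (2 equiv), THF, 0 °C → rt
Reagents that add atoms: none
Why: fluoride-induced cleavage of the tertiary silyl ether under non-acidic conditions frees the C1 hydroxyl without risk of ionizing the two benzylic ether carbons of the strained bicycle.

**Compound list**
1 | veratraldehyde (3,4-dimethoxybenzaldehyde) | COc1ccc(C=O)cc1OC | starting material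
2 | methyl acrylate | C=CC(=O)OC | starting material
3 | methyl 2-[(3,4-dimethoxyphenyl)(hydroxy)methyl]prop-2-enoate, racemic | COC(=O)C(=C)C(O)c1ccc(OC)c(OC)c1 | intermediate
4 | 2-[(3,4-dimethoxyphenyl)(hydroxy)methyl]prop-2-en-1-ol, racemic | OCC(=C)C(O)c1ccc(OC)c(OC)c1 | intermediate
5 | 2-[(3,4-dimethoxyphenyl)(hydroxy)methyl]prop-2-en-1-yl pivalate, racemic | CC(C)(C)C(=O)OCC(=C)C(O)c1ccc(OC)c(OC)c1 | intermediate
6 | (S)-2-[(3,4-dimethoxyphenyl)(hydroxy)methyl]prop-2-en-1-yl pivalate | CC(C)(C)C(=O)OCC(=C)[C@@H](O)c1ccc(OC)c(OC)c1 | intermediate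
7 | allyl bromide | C=CCBr | starting material
8 | (S)-2-[(allyloxy)(3,4-dimethoxyphenyl)methyl]prop-2-en-1-yl pivalate | CC(C)(C)C(=O)OCC(=C)[C@@H](OCC=C)c1ccc(OC)c(OC)c1 | intermediate
9 | (S)-[2-(3,4-dimethoxyphenyl)-2,5-dihydrofuran-3-yl]methyl pivalate | COc1ccc(cc1OC)[C@@H]1OCC=C1COC(=O)C(C)(C)C | intermediate
10 | (E)-3,4-dimethoxybenzaldehyde oxime | COc1ccc(/C=N/O)cc1OC | intermediate
11 | (Z)-N-hydroxy-3,4-dimethoxybenzimidoyl chloride (hydroximoyl chloride) | O/N=C(\Cl)c1ccc(OC)c(OC)c1 | intermediate (not isolated)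
12 | 3,4-dimethoxybenzonitrile oxide | COc1ccc(cc1OC)C#[N+][O-] | intermediate (not isolated)
13 | [(3aR,6S,6aS)-3,6-bis(3,4-dimethoxyphenyl)-3a,4,6,6a-tetrahydrofuro[3,4-d]isoxazol-6a-yl]methyl pivalate (isoxazoline cis-fused to ring B; C1–O and C5–C6 cis, anti to the C2 aryl) | COc1ccc(cc1OC)C1=NO[C@@]2(COC(=O)C(C)(C)C)[C@H](c3ccc(OC)c(OC)c3)OC[C@@H]12 | intermediate
14 | [(2S,3S,4R)-2-(3,4-dimethoxyphenyl)-4-[(3,4-dimethoxyphenyl)(imino)methyl]-3-hydroxyoxolan-3-yl]methyl pivalate | COc1ccc(cc1OC)C(=N)[C@@H]1CO[C@@H](c2ccc(OC)c(OC)c2)[C@@]1(O)COC(=O)C(C)(C)C | intermediate (not isolated)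
15 | [(2S,3S,4R)-4-(3,4-dimethoxybenzoyl)-2-(3,4-dimethoxyphenyl)-3-hydroxyoxolan-3-yl]methyl pivalate | COc1ccc(cc1OC)C(=O)[C@@H]1CO[C@@H](c2ccc(OC)c(OC)c2)[C@@]1(O)COC(=O)C(C)(C)C | intermediate
16 | [(2S,3S,4R)-3-[(tert-butyldimethylsilyl)oxy]-4-(3,4-dimethoxybenzoyl)-2-(3,4-dimethoxyphenyl)oxolan-3-yl]methyl pivalate | COc1ccc(cc1OC)C(=O)[C@@H]1CO[C@@H](c2ccc(OC)c(OC)c2)[C@@]1(O[Si](C)(C)C(C)(C)C)COC(=O)C(C)(C)C | intermediate
17 | (2S,3S,4S)-3-[(tert-butyldimethylsilyl)oxy]-2-(3,4-dimethoxyphenyl)-4-[(R)-(3,4-dimethoxyphenyl)(hydroxy)methyl]-3-(hydroxymethyl)oxolane | COc1ccc(cc1OC)[C@H](O)[C@@H]1CO[C@@H](c2ccc(OC)c(OC)c2)[C@@]1(O[Si](C)(C)C(C)(C)C)CO | intermediate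
18 | [(2S,3S,4S)-3-[(tert-butyldimethylsilyl)oxy]-2-(3,4-dimethoxyphenyl)-4-[(R)-(3,4-dimethoxyphenyl)(hydroxy)methyl]oxolan-3-yl]methyl 4-methylbenzenesulfonate | COc1ccc(cc1OC)[C@H](O)[C@@H]1CO[C@@H](c2ccc(OC)c(OC)c2)[C@@]1(O[Si](C)(C)C(C)(C)C)COS(=O)(=O)c3ccc(C)cc3 | intermediate
19 | (1S,2S,5S,6R)-1-[(tert-butyldimethylsilyl)oxy]-2,6-bis(3,4-dimethoxyphenyl)-3,7-dioxabicyclo[3.3.0]octane | COc1ccc([C@@H]2OC[C@]3(O[Si](C)(C)C(C)(C)C)[C@H](c4ccc(OC)c(OC)c4)OC[C@@H]23)cc1OC | intermediate
20 | (1S,2S,5S,6R)-2,6-bis(3,4-dimethoxyphenyl)-3,7-dioxabicyclo[3.3.0]octan-1-ol (CNP0422369.10) | COc1ccc([C@@H]2OC[C@]3(O)[C@H](c4ccc(OC)c(OC)c4)OC[C@@H]23)cc1OC | target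

**Step count**
Total: 14 steps. Longest linear sequence: 13 steps (steps 1–6 and 8–14, from veratraldehyde and methyl acrylate); step 7 is a one-step branch.

**Steps most likely to fail**

Step 13 (closure of ring A). The displacement has to build the trans ring fusion at a neopentyl-type carbon and may be slow. Meanwhile the silyl group may migrate from the C1 oxygen to the C6 alkoxide, after which the freed tertiary alkoxide would close a spiro-epoxide onto C8. The fallback closes ring A from the other end. Setting out from 17, Bu4NF in THF would remove the silyl group and give (2S,3S,4S)-2-(3,4-dimethoxyphenyl)-4-[(R)-(3,4-dimethoxyphenyl)(hydroxy)methyl]-3-(hydroxymethyl)oxolan-3-ol, the triol F1. Brief exposure to catalytic 10-camphorsulfonic acid in CH2Cl2 at 0 °C would ionize the electron-rich benzylic C6 hydroxyl and let the primary C8 hydroxyl capture the cation, so the bond formed is C6–O7. This is the classical acid-mediated closure of furofuran lignans. The tertiary C1 hydroxyl could only give an oxetane and should not compete, and the aryl group is expected to settle trans to C4. The fallback comes back to the route at the target 20.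

Step 8 (cycloaddition). Addition to the hindered trisubstituted alkene may be outrun by dimerization of the nitrile oxide to the furoxan, and the facial or regiochemical preference may erode. The fallback uses a metal alkoxide to steer the dipole. Setting out from 9, i-Bu2AlH (CH2Cl2, −78 °C) would remove the pivalate and give (S)-[2-(3,4-dimethoxyphenyl)-2,5-dihydrofuran-3-yl]methanol, the allylic alcohol F2. Its magnesium alkoxide (EtMgBr, CH2Cl2, 0 °C) would be treated with isolated hydroximoyl chloride 11, prepared from 10 with N-chlorosuccinimide. In this magnesium alkoxide-directed nitrile oxide cycloaddition the metal binds both the alkoxide and the dipole oxygen, which accelerates the addition and delivers the oxygen to the carbon bearing the alkoxymethyl arm (C1), while the C2 aryl still dictates the face. The product would be [(3aR,6S,6aS)-3,6-bis(3,4-dimethoxyphenyl)-3a,4,6,6a-tetrahydrofuro[3,4-d]isoxazol-6a-yl]methanol, the hydroxymethyl isoxazoline F3. Pivaloyl chloride in pyridine would return to the route at 13.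

Step 11 (reduction at C6). Hydride may add to the wrong face of the C6 carbonyl, giving the C6 epimer.

**Further compounds**
F1 | step 13 | (2S,3S,4S)-2-(3,4-dimethoxyphenyl)-4-[(R)-(3,4-dimethoxyphenyl)(hydroxy)methyl]-3-(hydroxymethyl)oxolan-3-ol | COc1ccc(cc1OC)[C@H](O)[C@@H]1CO[C@@H](c2ccc(OC)c(OC)c2)[C@@]1(O)CO
F2 | step 8 | (S)-[2-(3,4-dimethoxyphenyl)-2,5-dihydrofuran-3-yl]methanol | COc1ccc(cc1OC)[C@@H]1OCC=C1CO
F3 | step 8 | [(3aR,6S,6aS)-3,6-bis(3,4-dimethoxyphenyl)-3a,4,6,6a-tetrahydrofuro[3,4-d]isoxazol-6a-yl]methanol | COc1ccc(cc1OC)C1=NO[C@@]2(CO)[C@H](c3ccc(OC)c(OC)c3)OC[C@@H]12
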